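**Retrosynthetic overview**
- The oxirane is made last: hydroxyl-directed oxygen transfer to the (E)-C3=C4 olefin of the acyclic bromohydrin 10, with the C6 carbinol relaying both new stereocentres (4,6-syn).
- 10 comes from invertive bromide opening at C7 of epoxy chloride 9, which comes from the Sharpless epoxy alcohol 8 (the only reagent-controlled step; sets C6 and C7).
- 8 comes from trienol 7, made by allyl–alkenyl coupling of dienyl bromide 4 with the alkenylalane from propargyl alcohol.
- 4 comes from commercial (E)-3-methylpent-2-en-4-yn-1-ol by alkyne bromination and anti-hydrochlorination, which gives the (Z)-bromochlorovinyl group.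
- Ring order: a transient C6–C7 oxirane (opened again in step 7), then the C3–C4 oxirane, the only ring of the target, in the final step.

Assumption: the oxirane is taken to arise in the alga by late-stage oxygen transfer to the (E)-C3=C4 olefin of the fully halogenated 6-hydroxy triene (the stage before the furanoid congeners), and (E)-3-methylpent-2-en-4-yn-1-ol is bought as the pure E isomer.

Chain locants used below are those of the target: C1 = CHBr, C2 = CCl, C3 = C(CH3), C4 = CH, C5 = CH2, C6 = CHOH, C7 = CBr(CH3), C8 = CH2Cl.

**Step 1**
Reactants: 1 (E)-3-methylpent-2-en-4-yn-1-ol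
Product: 2 (E)-5-bromo-3-methylpent-2-en-4-yn-1-ol
Conditions: NBS (1.1 equiv), AgNO3 (10 mol%), acetone, 20 °C, dark
Reagents that add atoms: N-bromosuccinimide, O=C1CCC(=O)N1Br
Why: AgNO3-catalysed electrophilic bromination of the terminal alkyne C–H by NBS is selective for the alkyne over the trisubstituted olefin and the free hydroxyl, and no stereocentre is involved.

**Step 2**
Reactants: 2 (E)-5-bromo-3-methylpent-2-en-4-yn-1-ol
Product: 3 (2E,4Z)-5-bromo-4-chloro-3-methylpenta-2,4-dien-1-ol
Conditions: LiCl (3 equiv), Pd(OAc)2 (5 mol%), AcOH, 20 °C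
Reagents that add atoms: lithium chloride, [Li+].[Cl-]
Why: Divalent-palladium-catalysed anti-hydrochlorination of a 1-bromoalkyne (chloropalladation, then protodepalladation) puts chloride on the internal carbon anti to the metal and replaces the carbon–palladium bond by hydrogen with retention, so Cl and Br end cis (Z) with Br trans to the chain, and the (E)-olefin is untouched.

**Step 3**
Reactants: 3 (2E,4Z)-5-bromo-4-chloro-3-methylpenta-2,4-dien-1-ol
Product: 4 (1Z,3E)-1,5-dibromo-2-chloro-3-methylpenta-1,3-diene
Conditions: CBr4 (1.2 equiv), PPh3 (1.25 equiv), CH2Cl2, 0 °C; used after filtration through silica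
Reagents that add atoms: carbon tetrabromide, BrC(Br)(Br)Br
Why: Appel bromination activates the primary allylic hydroxyl and bromide displaces it in an SN2 step at 0 °C without allylic transposition or loss of either olefin geometry; no stereocentre is involved.

**Step 4**
Reactants: 4 (1Z,3E)-1,5-dibromo-2-chloro-3-methylpenta-1,3-diene; 5 prop-2-yn-1-ol (propargyl alcohol)
Product: 7 (2E,5E,7Z)-8-bromo-7-chloro-2,6-dimethylocta-2,5,7-trien-1-ol, via alkenylalane 6 (not isolated)
Conditions: 5, AlMe3 (3 equiv), Cp2ZrCl2 (0.25 equiv), CH2Cl2, 0 to 20 °C; then 4 (0.9 equiv), Pd(PPh3)4 (3 mol%), THF, 0 to 20 °C; aq. KNaC4H4O6 work-up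
Reagents that add atoms: trimethylaluminium, C[Al](C)C
Why: Negishi zirconium-catalysed syn-carboalumination places CH3 on the internal and aluminium on the terminal alkyne carbon (E-alkenylalane), and zerovalent-palladium-catalysed allyl–alkenyl cross-coupling joins it to the primary terminus of the allyl unit with retention of both olefin geometries, the allylic C–Br bond reacting far faster than the vinylic one.

**Step 5**
Reactants: 7 (2E,5E,7Z)-8-bromo-7-chloro-2,6-dimethylocta-2,5,7-trien-1-ol
Product: 8 [(2R,3R)-3-[(2E,4Z)-5-bromo-4-chloro-3-methylpenta-2,4-dien-1-yl]-2-methyloxiran-2-yl]methanol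
Conditions: Ti(OiPr)4 (10 mol%), D-(−)-diethyl tartrate (12 mol%), tBuOOH (2 equiv, decane), 4 Å molecular sieves, CH2Cl2, −20 °C
Reagents that add atoms: tert-butyl hydroperoxide, CC(C)(C)OO
Why: Sharpless asymmetric epoxidation touches only the allylic-alcohol olefin, and D-(−)-tartrate delivers oxygen to the face that gives the (2R,3R)-epoxy alcohol (the sense that converts geraniol into its 2R,3R epoxide), which sets C6 as R and fixes C7 for the later inversion.

**Step 6**
Reactants: 8 [(2R,3R)-3-[(2E,4Z)-5-bromo-4-chloro-3-methylpenta-2,4-dien-1-yl]-2-methyloxiran-2-yl]methanol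
Product: 9 (2S,3R)-3-[(2E,4Z)-5-bromo-4-chloro-3-methylpenta-2,4-dien-1-yl]-2-(chloromethyl)-2-methyloxirane
Conditions: PPh3 (1.5 equiv), NaHCO3 (0.2 equiv), CCl4, 70 °C
Reagents that add atoms: carbon tetrachloride, ClC(Cl)(Cl)Cl
Why: Appel chlorination replaces the primary hydroxyl by chloride in an SN2 step under buffered neutral conditions that leave the oxirane intact, and no stereocentre is touched (the descriptor at C7 changes from R to S only because CH2Cl now outranks the ring carbon).

**Step 7**
Reactants: 9 (2S,3R)-3-[(2E,4Z)-5-bromo-4-chloro-3-methylpenta-2,4-dien-1-yl]-2-(chloromethyl)-2-methyloxirane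
Product: 10 (2R,3R,5E,7Z)-2,8-dibromo-1,7-dichloro-2,6-dimethylocta-5,7-dien-3-ol
Conditions: HBr (48% aq., 1.5 equiv), LiBr (5 equiv), Et2O, −30 to −10 °C
Reagents that add atoms: hydrogen bromide, Br
Why: Acid-promoted, borderline-SN2 (Markovnikov) oxirane opening lengthens the bond from oxygen to the tertiary carbon C7, so bromide enters anti at C7 with inversion (7R) while C6 keeps its oxygen and configuration (6R), attack at C6 being disfavoured because it is a secondary carbon next to a quaternary one; low temperature and excess bromide suppress hydration, HBr addition to the diene and chlorine participation.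

**Step 8**
Reactants: 10 (2R,3R,5E,7Z)-2,8-dibromo-1,7-dichloro-2,6-dimethylocta-5,7-dien-3-ol
Product: 11 (2R,3R)-3-bromo-1-[(2S,3R)-3-[(Z)-2-bromo-1-chloroethenyl]-3-methyloxiran-2-yl]-4-chloro-3-methylbutan-2-ol (target)
Conditions: VO(acac)2 (5 mol%), tBuOOH (1.5 equiv, decane), CH2Cl2, 0 °C; chromatography on neutral alumina
Reagents that add atoms: tert-butyl hydroperoxide, CC(C)(C)OO
Why: In this hydroxyl-directed epoxidation of a homoallylic alcohol (Sharpless–Mihelich type), the C6 hydroxyl binds the pentavalent vanadium alkylperoxide and delivers oxygen through a chair-like transition state with the C7 substituent equatorial, to the olefin face that gives the 4,6-syn epoxy alcohol, so C4 (S) and C3 (R) are both set from C6 with the (E)-geometry retained (CH3 cis to C5), while the electron-poor bromochlorovinyl olefin is inert and no base reaches the C6/C7 bromohydrin.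

**Compound list**
1 | (E)-3-methylpent-2-en-4-yn-1-ol | OC/C=C(C)/C#C | starting material
2 | (E)-5-bromo-3-methylpent-2-en-4-yn-1-ol | OC/C=C(C)/C#CBr | intermediate
3 | (2E,4Z)-5-bromo-4-chloro-3-methylpenta-2,4-dien-1-ol | OC/C=C(C)/C(Cl)=C/Br | intermediate
4 | (1Z,3E)-1,5-dibromo-2-chloro-3-methylpenta-1,3-diene | BrC/C=C(C)/C(Cl)=C/Br | intermediate
5 | prop-2-yn-1-ol (propargyl alcohol) | OCC#C | starting material
6 | alkenylalane, (E)-[3-(dimethylalumanyl)-2-methylprop-2-en-1-yl]oxy(dimethyl)alumane (Al on the terminal carbon, cis to CH3) | C[Al](C)OC/C(C)=C/[Al](C)C | intermediate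
7 | (2E,5E,7Z)-8-bromo-7-chloro-2,6-dimethylocta-2,5,7-trien-1-ol | OC/C(C)=C/C/C=C(C)/C(Cl)=C/Br | intermediate
8 | [(2R,3R)-3-[(2E,4Z)-5-bromo-4-chloro-3-methylpenta-2,4-dien-1-yl]-2-methyloxiran-2-yl]methanol | OC[C@@]1(C)O[C@@H]1C/C=C(C)/C(Cl)=C/Br | intermediate
9 | (2S,3R)-3-[(2E,4Z)-5-bromo-4-chloro-3-methylpenta-2,4-dien-1-yl]-2-(chloromethyl)-2-methyloxirane | ClC[C@@]1(C)O[C@@H]1C/C=C(C)/C(Cl)=C/Br | intermediate
10 | (2R,3R,5E,7Z)-2,8-dibromo-1,7-dichloro-2,6-dimethylocta-5,7-dien-3-ol | C[C@](Br)(CCl)[C@H](O)C/C=C(C)/C(Cl)=C/Br | intermediate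
11 | (2R,3R)-3-bromo-1-[(2S,3R)-3-[(Z)-2-bromo-1-chloroethenyl]-3-methyloxiran-2-yl]-4-chloro-3-methylbutan-2-ol (chain locants: 3R,4S,6R,7R,1Z) | C[C@](Br)(CCl)[C@H](O)C[C@@H]1O[C@@]1(C)/C(Cl)=C/Br | target

**Step count and risks**
Total: 8 steps. Longest linear sequence: 8 steps (1 to 11); propargyl alcohol 5 enters in step 4 without separate steps of its own.

The three steps most likely to fail are step 8, step 7 and step 4.

Step 8 carries the most risk. The facial selectivity rests on 1,3-induction through a homoallylic vanadium alkoxide and may be modest, turnover can be slow, and traces of acid can make the C6 hydroxyl attack the new vinyl oxirane at C3 to give a tetrahydrofuran. The fallback is reagent-controlled dioxirane epoxidation. It sets out from 10, whose hydroxyl is masked with Et3SiOTf and 2,6-lutidine in CH2Cl2 at −78 °C (no alkoxide forms, so the bromohydrin cannot close) to give triethylsilyl ether F1. Shi epoxidation with the enantiomer of the fructose-derived ketone (made from L-sorbose), KHSO5 (as Oxone) and K2CO3 buffer in MeCN/dimethoxymethane/water at 0 °C then gives epoxy silyl ether F2; this catalyst attacks the face that gives (S,S)-oxiranes from simple trans-olefins, which is 3R,4S here. HF·pyridine in THF/pyridine at 0 °C removes the silyl group and the sequence comes back to the route at 11.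

Step 7 may lose regio- or stereocontrol. The CH2Cl group lowers the cationic character of C7, so attack at C6 could compete, and participation by the chlorine would give retention at C7. The fallback reverses the order of the two halogenations. It sets out from 8, which is opened directly with HBr/LiBr in Et2O at −30 °C; a hydroxymethyl group deactivates the tertiary carbon less than chloromethyl and cannot bridge, and acid openings of 2-methyl-2,3-epoxy-1-ols are known to occur at the tertiary carbon with inversion. This gives bromodiol F3. Its primary hydroxyl is then exchanged for chloride under Appel conditions (PPh3, CCl4, 40 °C; the primary hydroxyl is activated first for steric reasons), and the sequence comes back to the route at 10. The Appel step is itself uncertain, because the primary carbon is neopentyl-like and the neighbouring bromine could migrate.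

Step 4 is a one-flask carboalumination and coupling. Methyl transfer from aluminium, insertion of zerovalent palladium into the vinylic C–Br bond, or E/Z leakage in the dienyl palladium intermediate could each lower the yield. The fallback is a copper-catalysed Grignard substitution followed by allylic oxidation. It sets out from 4, which reacts with 2-methylprop-1-enylmagnesium bromide and CuI (5 mol%) in THF at −40 °C at the primary allylic carbon (the fully substituted far end of the allyl unit blocks transposition) to give prenyl triene F4. SeO2 (catalytic) with tBuOOH in CH2Cl2 at 20 °C then oxidises the (E)-methyl group of the more electron-rich prenyl olefin to the (E)-allylic alcohol, and the sequence comes back to the route at 7, one step longer.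

**Further compounds**
F1 | step 8 | triethyl{[(2R,3R,5E,7Z)-2,8-dibromo-1,7-dichloro-2,6-dimethylocta-5,7-dien-3-yl]oxy}silane | C[C@](Br)(CCl)[C@H](O[Si](CC)(CC)CC)C/C=C(C)/C(Cl)=C/Br
F2 | step 8 | triethylsilyl ether of 11 at the C6 oxygen | C[C@](Br)(CCl)[C@H](O[Si](CC)(CC)CC)C[C@@H]1O[C@@]1(C)/C(Cl)=C/Br
F3 | step 7 | (2S,3R,5E,7Z)-2,8-dibromo-7-chloro-2,6-dimethylocta-5,7-diene-1,3-diol | C[C@](Br)(CO)[C@H](O)C/C=C(C)/C(Cl)=C/Br
F4 | step 4 | (1Z,3E)-1-bromo-2-chloro-3,7-dimethylocta-1,3,6-triene | CC(C)=CC/C=C(C)/C(Cl)=C/Br
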